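**Strategy.** Atom labels: quinone ring C1(=O), C2(NH2), C3(H), C4(=O); benzenoid ring C5 (acyl), C6 (OH), C7 (CH3), C8 (H). The route rests on disconnecting the C3–C4 bond of the quinone ring. A benzocyclobutenone whose sp3 carbon (future C1) carries methoxy and a 1-ethoxyvinyl group (C2=C3) is heated: strain-releasing 4π ring opening gives an o-quinoid dienylketene whose ketene carbon (C4, peri to the C5 acyl group) closes onto C3 by 6π electrocyclization, creating the para-dioxygenated ring in one operation. The cyclobutenone comes from a Parham cyclization; the complete polypropionate enone side chain is carried through, and ethoxy is exchanged for NH2 at the end.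

Key step: step 20

Remark (assumption): side-chain carbons are numbered C1 (carboxyl) to C11 (aryl ketone carbon); the quaternary benzylic carbon made in step 16 is racemic and the C11 carbinol made in step 17 is an epimer mixture, both centres become sp2 in steps 19 and 20, so they carry no descriptor in the SMILES of 30–35.

**Side chain (steps 1–12)**

Step 1
Reactants: 1 (R)-4-benzyl-3-propanoyl-1,3-oxazolidin-2-one; 2 propanal
Product: 4 (4R)-4-benzyl-3-[(2R,3S)-3-hydroxy-2-methylpentanoyl]-1,3-oxazolidin-2-one, via (Z)-dibutylboron enolate 3 (not isolated)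
Conditions: Bu2BOTf, i-Pr2NEt, CH2Cl2, 0 °C; 2, −78 → 0 °C; then pH 7 buffer, MeOH, H2O2
Reagents that add atoms: none
Why: Evans syn aldol through a Zimmerman–Traxler chair, in which the (R)-benzyl auxiliary should set (2R,3S); only the C2 centre is kept.

Step 2
Reactants: 4
Product: 5 (4R)-4-benzyl-3-[(2R)-2-methyl-3-oxopentanoyl]-1,3-oxazolidin-2-one
Conditions: SO3·pyridine, DMSO, Et3N, CH2Cl2, −10 °C
Reagents that add atoms: none
Why: Parikh–Doering oxidation should give the β-ketoimide without epimerization at C2, because allylic strain in the imide disfavours enolization toward C2.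

Step 3
Reactants: 5; 6 methacrolein
Product: 8 (4R)-4-benzyl-3-[(2R,4S,5R)-5-hydroxy-2,4,6-trimethyl-3-oxohept-6-enoyl]-1,3-oxazolidin-2-one, via (E)-dicyclohexylboron enolate 7 (not isolated)
Conditions: (c-C6H11)2BCl, EtNMe2, Et2O, 0 °C; 6, −78 → −20 °C; then pH 7 buffer, MeOH, H2O2, 0 °C
Reagents that add atoms: none
Why: Anti aldol of the β-ketoimide (E)-boron enolate via a chair transition state, in which the C2 methyl stereocentre should direct the enolate face to give the 2,4-anti-4,5-anti adduct; the achiral enal imposes no competing bias.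

Step 4
Reactants: 8
Product: 9 (4R)-4-benzyl-3-[(2R,3S,4R,5R)-3,5-dihydroxy-2,4,6-trimethylhept-6-enoyl]-1,3-oxazolidin-2-one
Conditions: Zn(BH4)2, CH2Cl2/Et2O, −78 → −40 °C; aq. NH4Cl
Reagents that add atoms: none
Why: Chelation-controlled 1,3-syn reduction of the β-hydroxy ketone, in which the zinc chelate should deliver hydride to set C3–OH syn to C5–OH.

Step 5
Reactants: 9
Product: 10 (4R)-4-benzyl-3-{(2R)-2-[(4S,5R,6R)-2,2-di-tert-butyl-5-methyl-6-(prop-1-en-2-yl)-1,3,2-dioxasilinan-4-yl]propanoyl}-1,3-oxazolidin-2-one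
Conditions: t-Bu2Si(OTf)2, 2,6-lutidine, CH2Cl2, 0 °C
Reagents that add atoms: di-tert-butylsilyl bis(trifluoromethanesulfonate), CC(C)(C)[Si](OS(=O)(=O)C(F)(F)F)(OS(=O)(=O)C(F)(F)F)C(C)(C)C
Why: Silylene protection of the syn-1,3-diol as a six-membered dioxasilinane, which also prevents lactonization onto the imide.

Step 6
Reactants: 10
Product: 12 (2R)-2-[(4S,5R,6R)-2,2-di-tert-butyl-5-methyl-6-(prop-1-en-2-yl)-1,3,2-dioxasilinan-4-yl]propanoic acid, via peroxy acid 11 (not isolated)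
Conditions: LiOH, H2O2, THF/H2O, 0 °C; Na2SO3; then 1 M HCl to pH 4
Reagents that add atoms: hydrogen peroxide, OO
Why: Hydroperoxide hydrolysis of the N-acyl oxazolidinone should cleave the exocyclic carbonyl selectively without touching C2.

Step 7
Reactants: 12
Product: 13 tert-butyl (2R)-2-[(4S,5R,6R)-2,2-di-tert-butyl-5-methyl-6-(prop-1-en-2-yl)-1,3,2-dioxasilinan-4-yl]propanoate
Conditions: O-tert-butyl-N,N′-diisopropylisourea, CH2Cl2, rt
Reagents that add atoms: O-tert-butyl-N,N′-diisopropylisourea, CC(C)N=C(OC(C)(C)C)NC(C)C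
Why: Neutral isourea esterification should give a tert-butyl ester that resists the organolithium steps ahead.

Step 8
Reactants: 13
Product: 15 tert-butyl (2R)-2-[(4S,5S,6S)-2,2-di-tert-butyl-6-[(2S)-1-hydroxypropan-2-yl]-5-methyl-1,3,2-dioxasilinan-4-yl]propanoate, via B-alkyl-9-BBN adduct 14 (not isolated)
Conditions: 9-BBN, THF, 0 °C → rt; then NaOH, H2O2, 0 °C
Reagents that add atoms: hydrogen peroxide, OO
Why: Anti-Markovnikov hydroboration–oxidation, in which the bulky borane should attack the 1,1-disubstituted alkene anti to the ring carbon in the conformer of least allylic strain, setting C6 anti to the C5 oxygen.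

Step 9
Reactants: 15
Product: 16 tert-butyl (2R)-2-[(4S,5S,6R)-2,2-di-tert-butyl-5-methyl-6-[(2R)-1-oxopropan-2-yl]-1,3,2-dioxasilinan-4-yl]propanoate
Conditions: Dess–Martin periodinane, NaHCO3, CH2Cl2, 0 °C → rt; used crude
Reagents that add atoms: none
Why: Buffered Dess–Martin oxidation should give the α-chiral aldehyde without epimerization.

Step 10
Reactants: 16; 17 cis-but-2-ene
Product: 19 tert-butyl (2R)-2-[(4S,5S,6S)-2,2-di-tert-butyl-6-[(2S,3S,4R)-3-hydroxy-4-methylhex-5-en-2-yl]-5-methyl-1,3,2-dioxasilinan-4-yl]propanoate, via (Z)-crotyldiisopinocampheylborane 18 (not isolated)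
Conditions: 17, KOt-Bu, n-BuLi, THF, −78 → −45 °C; (−)-Ipc2BOMe [from (+)-α-pinene], −78 °C; BF3·OEt2; 16, −78 °C; then NaOH, H2O2
Reagents that add atoms: none
Why: Brown (Z)-crotylboration through a chair transition state: the Z geometry gives 7,8-syn and the reagent adds to the Si face of the aldehyde, which coincides with the anti-Felkin preference of (Z)-crotylboranes for α-methyl aldehydes (matched pair) and sets 6,7-anti.

Step 11
Reactants: 19
Product: 20 tert-butyl (2R)-2-[(4S,5S,6S)-2,2-di-tert-butyl-6-[(2S,3S,4R)-3-[(tert-butyldimethylsilyl)oxy]-4-methylhex-5-en-2-yl]-5-methyl-1,3,2-dioxasilinan-4-yl]propanoate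
Conditions: TBSOTf, 2,6-lutidine, CH2Cl2, −78 → 0 °C
Reagents that add atoms: tert-butyldimethylsilyl trifluoromethanesulfonate, CC(C)(C)[Si](C)(C)OS(=O)(=O)C(F)(F)F
Why: Silyl triflate silylation should protect the hindered C7 hydroxyl.

Step 12
Reactants: 20; 6 methacrolein
Product: 21 tert-butyl (2R)-2-[(4S,5S,6S)-2,2-di-tert-butyl-6-[(2S,3S,4R,5E)-3-[(tert-butyldimethylsilyl)oxy]-4,6-dimethyl-7-oxohept-5-en-2-yl]-5-methyl-1,3,2-dioxasilinan-4-yl]propanoate
Conditions: second-generation Hoveyda–Grubbs catalyst RuCl2(H2IMes)(=CH-C6H4-2-O-i-Pr), excess 6, CH2Cl2, 40 °C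
Reagents that add atoms: none
Why: Olefin cross-metathesis of the terminal alkene with methacrolein should give the trisubstituted enal as the thermodynamically favoured E isomer.

**Aromatic part (steps 13–16)**

Step 13
Reactants: 22 5-bromo-2-methylphenol
Product: 23 5-bromo-4-iodo-2-methylphenol
Conditions: N-iodosuccinimide, TsOH (cat.), MeCN, 0 °C → rt
Reagents that add atoms: N-iodosuccinimide, O=C1CCC(=O)N1I
Why: Electrophilic aromatic iodination should go para to the hydroxyl, the only free ortho position being flanked by OH and Br.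

Step 14
Reactants: 23
Product: 24 1-bromo-2-iodo-5-(methoxymethoxy)-4-methylbenzene
Conditions: MOMCl, i-Pr2NEt, CH2Cl2, 0 °C → rt
Reagents that add atoms: chloromethyl methyl ether, COCCl
Why: O-alkylation gives the MOM ether, which survives the organometallic steps and later directs the ortho-metalation.

Step 15
Reactants: 24; 25 dimethyl oxalate
Product: 27 methyl 2-[2-bromo-4-(methoxymethoxy)-5-methylphenyl]-2-oxoacetate, via arylmagnesium chloride 26 (not isolated)
Conditions: i-PrMgCl·LiCl, THF, −40 °C; then into excess 25, THF, −78 °C; aq. NH4Cl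
Reagents that add atoms: none
Why: Iodine–magnesium exchange is selective for iodine over bromine, and acylation of the aryl Grignard by the oxalate should stop at the α-keto ester.

Step 16
Reactants: 27; 28 ethyl vinyl ether
Product: 31 methyl 2-[2-bromo-4-(methoxymethoxy)-5-methylphenyl]-3-ethoxy-2-methoxybut-3-enoate (racemic), via 1-ethoxyvinyllithium 29 (not isolated), via lithium alkoxide 30 (not isolated)
Conditions: 28, t-BuLi, THF, −78 → 0 °C; 27, −78 °C; then MeOTf, −78 → 0 °C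
Reagents that add atoms: methyl trifluoromethanesulfonate, COS(=O)(=O)C(F)(F)F
Why: 1,2-Addition of the α-lithiated enol ether to the ketone of the α-keto ester (more electrophilic than the ester), then O-methylation of the alkoxide, installs C1 with its oxygen and the C2=C3 unit.

**Union and end game (steps 17–24)**

Step 17
Reactants: 31; 21
Product: 33 C11 carbinol in which the CHO of 21 has become CH(OH)–Ar with Ar = 2-bromo-3-(3-ethoxy-1,2-dimethoxy-1-oxobut-3-en-2-yl)-6-(methoxymethoxy)-5-methylphenyl (diastereomer mixture), via aryllithium 32 (not isolated)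
Conditions: LiTMP (lithium 2,2,6,6-tetramethylpiperidide, from TMPH and n-BuLi), THF, −78 °C; then 21, −78 °C; aq. NH4Cl at −78 °C
Reagents that add atoms: none
Why: Directed ortho-lithiation at the ring C–H flanked by the MOM ether and bromine (the ester has no α-hydrogen), then 1,2-addition of the aryllithium to the enal; the C11 configuration is irrelevant because it is oxidized in step 19.

Step 18
Reactants: 33
Product: 35 benzocyclobutenone 8-(1-ethoxyethenyl)-8-methoxy-4-(methoxymethoxy)-3-methylbicyclo[4.2.0]octa-1,3,5-trien-7-one bearing the C11 carbinol side chain at C5 (diastereomer mixture), via dilithiated intermediate 34 (not isolated)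
Conditions: t-BuLi (3.1 equiv), THF/Et2O, −100 → −78 °C; AcOH quench at −78 °C
Reagents that add atoms: none
Why: Parham cyclization: after deprotonation of the hydroxyl, bromine–lithium exchange gives an aryllithium that should acylate itself on the adjacent non-enolizable ester (four-membered ring closure favoured by the quaternary centre), the tetrahedral adduct releasing the strained ketone only on work-up.

Step 19
Reactants: 35
Product: 36 the C11 ketone of 35: 5-[(E)-enoyl side chain]-8-(1-ethoxyethenyl)-8-methoxy-4-(methoxymethoxy)-3-methylbicyclo[4.2.0]octa-1,3,5-trien-7-one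
Conditions: Dess–Martin periodinane, NaHCO3, CH2Cl2, 0 °C → rt
Reagents that add atoms: none
Why: Buffered Dess–Martin oxidation of the allylic-benzylic alcohol installs the aryl enone and removes the hydroxyl that could otherwise trap the ketene of the next step.

Step 20
Reactants: 36
Product: 39 8-[(E)-enoyl side chain]-3-ethoxy-4-methoxy-7-(methoxymethoxy)-6-methylnaphthalen-1-ol, via o-quinoid dienylketene 37 (not isolated), via 2H-naphthalen-1-one tautomer 38 (not isolated)
Conditions: degassed p-xylene, 135 °C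
Reagents that add atoms: none
Why: Moore rearrangement (thermal ring expansion of a 4-alkenyl-4-alkoxycyclobutenone, here benzo-fused): conrotatory 4π opening of the strained four-membered ring breaks the C1–C4 σ-bond and gives o-quinoid dienylketene 37, the methoxy donor rotating outward and the ethoxyvinyl group inward. Disrotatory 6π electrocyclization then joins the ketene carbon (C4) to the vinyl CH2 (C3), restoring the benzene ring in 38, which enolizes to naphthol 39. The ring closed is the six-membered ring C1–C4/C4a/C8a, by 6π electrocyclic closure, and no stereocentre is formed. The step needs inward rotation of the vinyl group (secured by the methoxy group), C–C closure instead of oxygen trapping of the ketene (secured by the methyl ether on the C1 oxygen and by the prior oxidation of C11–OH), and the right regiochemistry (fixed by the constitution of 36, since the vinyl group already sits on C1 and the only ketene carbon is C4). Release of cyclobutene strain and the gain of naphthalene aromaticity should drive the cascade.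

Step 21
Reactants: 39
Product: 40 5-[(E)-enoyl side chain]-2-ethoxy-6-(methoxymethoxy)-7-methylnaphthalene-1,4-dione
Conditions: PhI(OAc)2, MeCN/pH 7 aqueous buffer, 0 °C
Reagents that add atoms: water, O
Why: Oxidative demethylation of the para-methoxynaphthol with the hypervalent iodine reagent (water adds at C1, methanol leaves) should give the 1,4-quinone and keep the 2-ethoxy group.

Step 22
Reactants: 40
Product: 41 2-amino-5-[(E)-enoyl side chain]-6-(methoxymethoxy)-7-methylnaphthalene-1,4-dione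
Conditions: NH3 (2 M in EtOH), THF, 0 °C → rt
Reagents that add atoms: ammonia, N
Why: Addition–elimination at C2 of the 2-alkoxyquinone (a vinylogous ester) should replace ethoxy by NH2; the tert-butyl ester and the hindered enone do not react with ammonia.

Step 23
Reactants: 41
Product: 42 the free phenol and free C1 carboxylic acid of 41 (C7–OTBS and C3/C5 silylene retained)
Conditions: TMSOTf, 2,2′-bipyridyl, CH2Cl2, 0 °C → rt; then H2O, THF
Reagents that add atoms: none
Why: Silyl-triflate-mediated cleavage should convert the aryl MOM ether into the aryl silyl ether and the tert-butyl ester into the silyl ester (loss of isobutene), both hydrolysed by water, while the alkyl silyl ethers stay and the C5 oxygen remains masked so that no lactone can form.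

Step 24
Reactants: 42
Product: 43 (2R,3S,4S,5S,6S,7S,8R,9E)-11-(6-amino-2-hydroxy-3-methyl-5,8-dioxo-5,8-dihydronaphthalen-1-yl)-3,5,7-trihydroxy-2,4,6,8,10-pentamethyl-11-oxoundec-9-enoic acid (CNP0287228.1)
Conditions: HF·pyridine, pyridine, THF, 0 °C → rt; pH 7 buffer work-up
Reagents that add atoms: none
Why: Fluoride desilylation removes the TBS ether and the silylene; buffering with pyridine should keep the 5-hydroxy acid from lactonizing and leaves the aminoquinone and enone untouched.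

**Compound list**

1 | (R)-4-benzyl-3-propanoyl-1,3-oxazolidin-2-one | CCC(=O)N1[C@H](Cc2ccccc2)COC1=O | starting material
2 | propanal | CCC=O | starting material
3 | (Z)-dibutylboron enolate of 1 | C/C=C(\OB(CCCC)CCCC)N1[C@H](Cc2ccccc2)COC1=O | intermediate
4 | (4R)-4-benzyl-3-[(2R,3S)-3-hydroxy-2-methylpentanoyl]-1,3-oxazolidin-2-one | CC[C@H](O)[C@@H](C)C(=O)N1[C@H](Cc2ccccc2)COC1=O | intermediate
5 | (4R)-4-benzyl-3-[(2R)-2-methyl-3-oxopentanoyl]-1,3-oxazolidin-2-one | CCC(=O)[C@@H](C)C(=O)N1[C@H](Cc2ccccc2)COC1=O | intermediate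
6 | methacrolein (2-methylprop-2-enal) | C=C(C)C=O | starting material
7 | (E)-dicyclohexylboron enolate of 5 | C/C=C(/OB(C1CCCCC1)C1CCCCC1)[C@@H](C)C(=O)N1[C@H](Cc2ccccc2)COC1=O | intermediate
8 | (4R)-4-benzyl-3-[(2R,4S,5R)-5-hydroxy-2,4,6-trimethyl-3-oxohept-6-enoyl]-1,3-oxazolidin-2-one | C=C(C)[C@H](O)[C@H](C)C(=O)[C@@H](C)C(=O)N1[C@H](Cc2ccccc2)COC1=O | intermediate
9 | (4R)-4-benzyl-3-[(2R,3S,4R,5R)-3,5-dihydroxy-2,4,6-trimethylhept-6-enoyl]-1,3-oxazolidin-2-one | C=C(C)[C@H](O)[C@H](C)[C@H](O)[C@@H](C)C(=O)N1[C@H](Cc2ccccc2)COC1=O | intermediate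
10 | (4R)-4-benzyl-3-{(2R)-2-[(4S,5R,6R)-2,2-di-tert-butyl-5-methyl-6-(prop-1-en-2-yl)-1,3,2-dioxasilinan-4-yl]propanoyl}-1,3-oxazolidin-2-one | C=C(C)[C@@H]1O[Si](C(C)(C)C)(C(C)(C)C)O[C@@H]([C@H]1C)[C@@H](C)C(=O)N2[C@H](Cc3ccccc3)COC2=O | intermediate
11 | peroxy acid corresponding to 12 | C=C(C)[C@@H]1O[Si](C(C)(C)C)(C(C)(C)C)O[C@@H]([C@H]1C)[C@@H](C)C(=O)OO | intermediate
12 | (2R)-2-[(4S,5R,6R)-2,2-di-tert-butyl-5-methyl-6-(prop-1-en-2-yl)-1,3,2-dioxasilinan-4-yl]propanoic acid | C=C(C)[C@@H]1O[Si](C(C)(C)C)(C(C)(C)C)O[C@@H]([C@H]1C)[C@@H](C)C(=O)O | intermediate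
13 | tert-butyl ester of 12 | C=C(C)[C@@H]1O[Si](C(C)(C)C)(C(C)(C)C)O[C@@H]([C@H]1C)[C@@H](C)C(=O)OC(C)(C)C | intermediate
14 | B-alkyl-9-borabicyclo[3.3.1]nonane adduct of 13 | C1CC2CCCC(C1)B2C[C@H](C)[C@@H]1O[Si](C(C)(C)C)(C(C)(C)C)O[C@@H]([C@H]1C)[C@@H](C)C(=O)OC(C)(C)C | intermediate
15 | tert-butyl (2R)-2-[(4S,5S,6S)-2,2-di-tert-butyl-6-[(2S)-1-hydroxypropan-2-yl]-5-methyl-1,3,2-dioxasilinan-4-yl]propanoate | OC[C@H](C)[C@@H]1O[Si](C(C)(C)C)(C(C)(C)C)O[C@@H]([C@H]1C)[C@@H](C)C(=O)OC(C)(C)C | intermediate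
16 | tert-butyl (2R)-2-[(4S,5S,6R)-2,2-di-tert-butyl-5-methyl-6-[(2R)-1-oxopropan-2-yl]-1,3,2-dioxasilinan-4-yl]propanoate | O=C[C@H](C)[C@@H]1O[Si](C(C)(C)C)(C(C)(C)C)O[C@@H]([C@H]1C)[C@@H](C)C(=O)OC(C)(C)C | intermediate
17 | cis-but-2-ene | C/C=C\C | starting material
18 | (Z)-crotyldiisopinocampheylborane from (−)-Ipc2BOMe | C/C=C\CB([C@@H]1C[C@@H]2C[C@H]([C@H]1C)C2(C)C)[C@@H]1C[C@@H]2C[C@H]([C@H]1C)C2(C)C | intermediate
19 | tert-butyl (2R)-2-[(4S,5S,6S)-2,2-di-tert-butyl-6-[(2S,3S,4R)-3-hydroxy-4-methylhex-5-en-2-yl]-5-methyl-1,3,2-dioxasilinan-4-yl]propanoate | C=C[C@@H](C)[C@H](O)[C@H](C)[C@@H]1O[Si](C(C)(C)C)(C(C)(C)C)O[C@@H]([C@H]1C)[C@@H](C)C(=O)OC(C)(C)C | intermediate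
20 | C7 tert-butyldimethylsilyl ether of 19 | C=C[C@@H](C)[C@H](O[Si](C)(C)C(C)(C)C)[C@H](C)[C@@H]1O[Si](C(C)(C)C)(C(C)(C)C)O[C@@H]([C@H]1C)[C@@H](C)C(=O)OC(C)(C)C | intermediate
21 | tert-butyl (2R)-2-[(4S,5S,6S)-2,2-di-tert-butyl-6-[(2S,3S,4R,5E)-3-[(tert-butyldimethylsilyl)oxy]-4,6-dimethyl-7-oxohept-5-en-2-yl]-5-methyl-1,3,2-dioxasilinan-4-yl]propanoate (enal, C1–C11) | C/C(=C\[C@@H](C)[C@H](O[Si](C)(C)C(C)(C)C)[C@H](C)[C@@H]1O[Si](C(C)(C)C)(C(C)(C)C)O[C@@H]([C@H]1C)[C@@H](C)C(=O)OC(C)(C)C)C=O | intermediate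
22 | 5-bromo-2-methylphenol | Cc1ccc(Br)cc1O | starting material
23 | 5-bromo-4-iodo-2-methylphenol | Cc1cc(I)c(Br)cc1O | intermediate
24 | 1-bromo-2-iodo-5-(methoxymethoxy)-4-methylbenzene | Cc1cc(I)c(Br)cc1OCOC | intermediate
25 | dimethyl oxalate | COC(=O)C(=O)OC | starting material
26 | [2-bromo-4-(methoxymethoxy)-5-methylphenyl]magnesium chloride | Cc1cc([Mg]Cl)c(Br)cc1OCOC | intermediate
27 | methyl 2-[2-bromo-4-(methoxymethoxy)-5-methylphenyl]-2-oxoacetate | Cc1cc(C(=O)C(=O)OC)c(Br)cc1OCOC | intermediate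
28 | ethyl vinyl ether | C=COCC | starting material
29 | 1-ethoxyvinyllithium | [Li]C(=C)OCC | intermediate
30 | lithium alkoxide of the adduct of 29 to 27 | Cc1cc(C(O[Li])(C(=C)OCC)C(=O)OC)c(Br)cc1OCOC | intermediate
31 | methyl 2-[2-bromo-4-(methoxymethoxy)-5-methylphenyl]-3-ethoxy-2-methoxybut-3-enoate (racemic) | Cc1cc(C(OC)(C(=C)OCC)C(=O)OC)c(Br)cc1OCOC | intermediate
32 | aryllithium from 31, lithiated between OMOM and Br | Cc1cc(C(OC)(C(=C)OCC)C(=O)OC)c(Br)c([Li])c1OCOC | intermediate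
33 | C11 carbinol, adduct of 32 to 21 (diastereomer mixture) | C/C(=C\[C@@H](C)[C@H](O[Si](C)(C)C(C)(C)C)[C@H](C)[C@@H]1O[Si](C(C)(C)C)(C(C)(C)C)O[C@@H]([C@H]1C)[C@@H](C)C(=O)OC(C)(C)C)C(O)c1c(OCOC)c(C)cc(C(OC)(C(=C)OCC)C(=O)OC)c1Br | intermediate
34 | lithium alkoxide/aryllithium from 33 | C/C(=C\[C@@H](C)[C@H](O[Si](C)(C)C(C)(C)C)[C@H](C)[C@@H]1O[Si](C(C)(C)C)(C(C)(C)C)O[C@@H]([C@H]1C)[C@@H](C)C(=O)OC(C)(C)C)C(O[Li])c1c(OCOC)c(C)cc(C(OC)(C(=C)OCC)C(=O)OC)c1[Li] | intermediate
35 | benzocyclobutenone with C11 carbinol side chain (diastereomer mixture) | C/C(=C\[C@@H](C)[C@H](O[Si](C)(C)C(C)(C)C)[C@H](C)[C@@H]1O[Si](C(C)(C)C)(C(C)(C)C)O[C@@H]([C@H]1C)[C@@H](C)C(=O)OC(C)(C)C)C(O)c1c(OCOC)c(C)cc2c1C(=O)C2(OC)C(=C)OCC | intermediate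
36 | benzocyclobutenone with C11 ketone (key-step substrate) | C/C(=C\[C@@H](C)[C@H](O[Si](C)(C)C(C)(C)C)[C@H](C)[C@@H]1O[Si](C(C)(C)C)(C(C)(C)C)O[C@@H]([C@H]1C)[C@@H](C)C(=O)OC(C)(C)C)C(=O)c1c(OCOC)c(C)cc2c1C(=O)C2(OC)C(=C)OCC | intermediate
37 | o-quinoid dienylketene | C/C(=C\[C@@H](C)[C@H](O[Si](C)(C)C(C)(C)C)[C@H](C)[C@@H]1O[Si](C(C)(C)C)(C(C)(C)C)O[C@@H]([C@H]1C)[C@@H](C)C(=O)OC(C)(C)C)C(=O)C1=C(OCOC)C(C)=C/C(=C(\OC)C(=C)OCC)C1=C=O | intermediate
38 | 3-ethoxy-4-methoxy-2H-naphthalen-1-one tautomer of 39 | C/C(=C\[C@@H](C)[C@H](O[Si](C)(C)C(C)(C)C)[C@H](C)[C@@H]1O[Si](C(C)(C)C)(C(C)(C)C)O[C@@H]([C@H]1C)[C@@H](C)C(=O)OC(C)(C)C)C(=O)c1c(OCOC)c(C)cc2c1C(=O)CC(OCC)=C2OC | intermediate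
39 | 8-acyl-3-ethoxy-4-methoxy-7-(methoxymethoxy)-6-methylnaphthalen-1-ol (acyl = protected C1–C11 enoyl chain) | C/C(=C\[C@@H](C)[C@H](O[Si](C)(C)C(C)(C)C)[C@H](C)[C@@H]1O[Si](C(C)(C)C)(C(C)(C)C)O[C@@H]([C@H]1C)[C@@H](C)C(=O)OC(C)(C)C)C(=O)c1c(OCOC)c(C)cc2c(OC)c(OCC)cc(O)c12 | intermediate
40 | 5-acyl-2-ethoxy-6-(methoxymethoxy)-7-methylnaphthalene-1,4-dione | C/C(=C\[C@@H](C)[C@H](O[Si](C)(C)C(C)(C)C)[C@H](C)[C@@H]1O[Si](C(C)(C)C)(C(C)(C)C)O[C@@H]([C@H]1C)[C@@H](C)C(=O)OC(C)(C)C)C(=O)c1c(OCOC)c(C)cc2c1C(=O)C=C(OCC)C2=O | intermediate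
41 | 5-acyl-2-amino-6-(methoxymethoxy)-7-methylnaphthalene-1,4-dione | C/C(=C\[C@@H](C)[C@H](O[Si](C)(C)C(C)(C)C)[C@H](C)[C@@H]1O[Si](C(C)(C)C)(C(C)(C)C)O[C@@H]([C@H]1C)[C@@H](C)C(=O)OC(C)(C)C)C(=O)c1c(OCOC)c(C)cc2c1C(=O)C=C(N)C2=O | intermediate
42 | free phenol and free acid of 41, silyl groups retained | C/C(=C\[C@@H](C)[C@H](O[Si](C)(C)C(C)(C)C)[C@H](C)[C@@H]1O[Si](C(C)(C)C)(C(C)(C)C)O[C@@H]([C@H]1C)[C@@H](C)C(=O)O)C(=O)c1c(O)c(C)cc2c1C(=O)C=C(N)C2=O | intermediate
43 | CNP0287228.1, (2R,3S,4S,5S,6S,7S,8R,9E)-configured acid | C/C(=C\[C@@H](C)[C@H](O)[C@H](C)[C@H](O)[C@H](C)[C@H](O)[C@@H](C)C(=O)O)C(=O)c1c(O)c(C)cc2c1C(=O)C=C(N)C2=O | target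

**Count and risks**

Total steps: 24. Longest linear sequence: 20 (steps 1–12, then 17–24); the aromatic branch (steps 13–16) is 4 steps.

Three steps most likely to fail:

1. Step 18 (Parham cyclization). What may go wrong: the aryllithium is protonated or attacks intermolecularly faster than it closes the strained four-membered ring, or the released ketone is attacked again. Fallback: use a Weinreb amide as the internal electrophile, whose chelated tetrahedral adduct cannot collapse before work-up. Setting out from 24, iodine–magnesium exchange (i-PrMgCl·LiCl) and acylation with N,N′-dimethoxy-N,N′-dimethyloxamide should give the α-keto Weinreb amide F1. Addition of 1-ethoxyvinyllithium and O-methylation as in step 16 gives the amide F2. Lithiation and addition to 21 as in step 17 gives the carbinol F3. Bromine–lithium exchange (t-BuLi, −100 °C) and cyclization onto the amide returns to the route at 35.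

2. Step 20 (key step). What may go wrong: the o-quinoid ketene is intercepted by the neighbouring C11 carbonyl oxygen, or the enone side chain degrades at 135 °C before electrocyclization is complete. Fallback: run the same ring expansion at the carbinol oxidation level and adjust the oxidation state afterwards. Setting out from 35, TESOTf/2,6-lutidine gives the C11 triethylsilyl ether F4. Thermolysis in p-xylene gives the naphthol F5. PhI(OAc)2 in aqueous MeCN gives the quinone F6. PPTS in EtOH removes only the triethylsilyl group to give the quinone alcohol F7. Dess–Martin oxidation returns to the route at 40.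

3. Step 17 (fragment union). What may go wrong: the ortho-bromo aryllithium loses LiBr (aryne formation), or it adds too slowly to the hindered enal at −78 °C. Fallback: fix the metalation site as an iodide and couple through a magnesium reagent. Setting out from 31, LiTMP followed by I2 at −78 °C gives the aryl iodide F8. Exchange with i-PrMgCl·LiCl at −40 °C is selective for iodine (bromide and ester survive) and gives an arylmagnesium species that tolerates higher temperature; its addition to 21 returns to the route at 33.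

Further compounds
F1 | step 18 | 2-[2-bromo-4-(methoxymethoxy)-5-methylphenyl]-N-methoxy-N-methyl-2-oxoacetamide | Cc1cc(C(=O)C(=O)N(C)OC)c(Br)cc1OCOC
F2 | step 18 | 2-[2-bromo-4-(methoxymethoxy)-5-methylphenyl]-3-ethoxy-N,2-dimethoxy-N-methylbut-3-enamide (racemic) | Cc1cc(C(OC)(C(=C)OCC)C(=O)N(C)OC)c(Br)cc1OCOC
F3 | step 18 | Weinreb amide analogue of 33 (diastereomer mixture) | C/C(=C\[C@@H](C)[C@H](O[Si](C)(C)C(C)(C)C)[C@H](C)[C@@H]1O[Si](C(C)(C)C)(C(C)(C)C)O[C@@H]([C@H]1C)[C@@H](C)C(=O)OC(C)(C)C)C(O)c1c(OCOC)c(C)cc(C(OC)(C(=C)OCC)C(=O)N(C)OC)c1Br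
F4 | step 20 | C11 triethylsilyl ether of 35 | C/C(=C\[C@@H](C)[C@H](O[Si](C)(C)C(C)(C)C)[C@H](C)[C@@H]1O[Si](C(C)(C)C)(C(C)(C)C)O[C@@H]([C@H]1C)[C@@H](C)C(=O)OC(C)(C)C)C(O[Si](CC)(CC)CC)c1c(OCOC)c(C)cc2c1C(=O)C2(OC)C(=C)OCC
F5 | step 20 | 3-ethoxy-4-methoxynaphthalen-1-ol with C11 triethylsilyloxy side chain | C/C(=C\[C@@H](C)[C@H](O[Si](C)(C)C(C)(C)C)[C@H](C)[C@@H]1O[Si](C(C)(C)C)(C(C)(C)C)O[C@@H]([C@H]1C)[C@@H](C)C(=O)OC(C)(C)C)C(O[Si](CC)(CC)CC)c1c(OCOC)c(C)cc2c(OC)c(OCC)cc(O)c12
F6 | step 20 | 2-ethoxy-1,4-naphthoquinone with C11 triethylsilyloxy side chain | C/C(=C\[C@@H](C)[C@H](O[Si](C)(C)C(C)(C)C)[C@H](C)[C@@H]1O[Si](C(C)(C)C)(C(C)(C)C)O[C@@H]([C@H]1C)[C@@H](C)C(=O)OC(C)(C)C)C(O[Si](CC)(CC)CC)c1c(OCOC)c(C)cc2c1C(=O)C=C(OCC)C2=O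
F7 | step 20 | 2-ethoxy-1,4-naphthoquinone with free C11 carbinol | C/C(=C\[C@@H](C)[C@H](O[Si](C)(C)C(C)(C)C)[C@H](C)[C@@H]1O[Si](C(C)(C)C)(C(C)(C)C)O[C@@H]([C@H]1C)[C@@H](C)C(=O)OC(C)(C)C)C(O)c1c(OCOC)c(C)cc2c1C(=O)C=C(OCC)C2=O
F8 | step 17 | methyl 2-[2-bromo-3-iodo-4-(methoxymethoxy)-5-methylphenyl]-3-ethoxy-2-methoxybut-3-enoate (racemic) | Cc1cc(C(OC)(C(=C)OCC)C(=O)OC)c(Br)c(I)c1OCOC
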